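## Conventions and remarks

- Unit 1 is the catechol flavanone (ring A = benzo ring, ring B = 3,4-dioxygenated phenyl on C2, ring C = pyran ring). Unit 2 is the naringenin (ring D = benzo ring, ring E = 4-oxygenated phenyl, ring F = pyran ring); its locants carry a double prime.
- Bn = benzyl; SEM = [2-(trimethylsilyl)ethoxy]methyl; TBS = tert-butyldimethylsilyl; TBDPS = tert-butyldiphenylsilyl. ArB = 3,4-bis(benzyloxy)phenyl. ArD = 2,4-bis(benzyloxy)-6-(SEM-oxy)phenyl.
- Remark (assumption): C4 of unit 1 is formed without control in step 12; both epimers are carried to step 19, where C4 becomes a carbonyl carbon, and the centre is written without configuration in between.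
- Remark (assumption): 1, 3 (as a THF solution), 8, 11, 16, 22, 30 and 31 are taken as catalogue compounds.

## Analysis of the target

The target 38 is a biflavanone in which C3 of a catechol-type flavanone (unit 1) is bonded to C8'' of a naringenin (unit 2). It has three stereocentres: C2 and C3 of unit 1 are both R, which places ring B and ring D on the same face of ring C (cis), and C2'' is S. C2'' lies on the far side of ring D and cannot be expected to follow the other two, so it needs its own control element. The cis arrangement is the weak point: C3–H is α to the C4 carbonyl and benzylic to ring D, and either flavanone can open to a chalcone by retro-oxa-Michael reaction, so acid, base or heat after the ketones are in place can move unit 1 to trans and scramble C2''. Seven phenols have to be carried masked and set free under neutral conditions. The C3–C8'' bond joins an sp3 carbon to an aryl carbon with an oxygen on each side and is best made before the surroundings are crowded. The strategy rests on ring A: C5, C7 and C8a carry oxygen in a 1,3,5 pattern, the ring is fused to ring C through C4a–C8a, and the pairs C8a/C8, C4a/C5 and C7/C6 can each be read as an alkyne with one oxygen-bearing carbon. The first two pairs are joined by the chain O1–C2–C3–C4, which holds both stereocentres of unit 1.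

## Retrosynthetic reasoning

**Last events (38 ⇐ 37 ⇐ 36).** The seven O–benzyl bonds are cut last, by hydrogenolysis, because this needs neither acid nor base. Before that, the C4 carbonyl of unit 1 is traced back to the carbinol of 36. Nothing in the skeleton is cut, but the gain is large: while C4 is sp3 and oxygenated, C3–H is not acidic, and every basic step can be run on the cis compound without risk.

**Ring F (36 ⇐ 35 ⇐ 34 ⇐ 29 + 32).** The O1''–C2'' bond is cut as an oxa-Michael addition. It is cut there because the closure creates C2'' at a point where a catalyst can control it, and because 35 has only one free phenol, so the ring cannot close to the wrong (6''-linked) isomer. 35 comes from 34 by loss of its two silicon-based groups with fluoride. 34 is cut at C4a''–C4'' into the chroman 29 and the enamide 32. The forward reaction has to metalate ring D at the single free position beside the SEM ether (aryllithium 33) and acylate it once.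

**Rings A and C (29 ⇐ 28 + 25).** C4a–C8a, C5–C6 and C7–C8 are cut together. This removes the whole benzo ring and opens the pyran ring in one operation and leaves an acyclic diyne 28 whose two stereocentres are ordinary sp3 carbons. The forward cycloaddition has to join three oxygen-bearing alkynes with the oxygen of 25 ending at C7, and it must not touch C2 and C3.

**The diyne (28 ⇐ 27 ⇐ 21 + 25; 21 ⇐ 20 ⇐ 19 ⇐ 15 + 16).** C4–C4a is cut as the addition of the magnesium acetylide 26 (made from 25) to aldehyde 21. O1–C8a is cut at the sp carbon, as the ethynylation of the secondary alcohol 15 with the two carbons of 16. Both cuts use the oxygen functions that the aldol chemistry below leaves behind, and the C2–O bond itself is never broken, so C2 keeps its configuration. The primary hydroxyl has to be masked while the secondary one is ethynylated (15) and unmasked and oxidized afterwards (20, 21).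

**The stereocentres (15 ⇐ 14 ⇐ 13 ⇐ 10 + 11).** C2–C3 is cut as an auxiliary-controlled syn-aldol reaction between imide 10 and aldehyde 11. This is the only place where the two stereocentres of unit 1 are made, and a syn-aldol pair becomes cis-2,3 once O1 and C4 are tied into ring C. Reduction then gives diol 14 and returns the auxiliary 8.

**Ring D building block (10 ⇐ 7 + 8; 7 ⇐ 5 ⇐ 2 + 3; 2 ⇐ 1).** The aryl–CH2 bond that becomes C3–C8'' is cut as the opening of 3 by aryllithium 4. The hindered bond is thus made first, on a flat arene, under the direction of the same SEM group that later directs the acylation of ring D. Ring D carries one SEM ether (the future O1'') and two benzyl ethers, so that later only one phenol is unveiled.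

**Small pieces (25 ⇐ 22 + 16; 32 ⇐ 30 + 31).** The third alkyne comes from 22 by the same ethynylation as in the main line, and the enamide from a Wittig reaction.

## Alternatives that were turned down

**Alternative 1:** Disconnection: O1–C2 and C3–C8'' are cut at once, leading to the ortho-hydroxyaryl ynone A1 and the ring D iodide A2. Forward key step: with Pd(OAc)2, SPhos and K3PO4, zerovalent palladium inserts into the C–I bond of A2. The divalent arylpalladium species activates the triple bond of A1, the ring A phenol attacks C2 in 6-endo mode, and reductive elimination joins C3 to ring D to give the 2,3-diarylchromone A3.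
- For: it is highly convergent, the two flat partners are each a few steps from catalogue phenols, no alkynyl ether has to be handled, and the crowded C3–aryl bond and ring C arise together. On step count and on robustness of intermediates it is stronger than the chosen route.
- Against: A3 has no stereocentre. Both C2 and C3 must then come from reduction of a tetrasubstituted, electron-rich C2=C3 bond shielded by a doubly ortho-substituted aryl group. Syn addition of hydrogen would give cis, which is an advantage, but an enantioselective version on 2,3-diarylchromones is not secured, and hydrogenation conditions also threaten the benzyl ethers and the C4 carbonyl. The cis flavanone would then exist with its C4 ketone in place while ring F is still to be built under basic conditions, which invites epimerization at C3. The 5-exo closure to an aurone and the slow coupling of the hindered iodide are further risks.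
- Comparison: the chosen route is longer and handles sensitive alkynyl ethers, but it sets both centres in one auxiliary-controlled step and keeps C4 as a carbinol until ring F is closed.

**Alternative 2:** Disconnection: C2–C3 of unit 1, leading to the α-diazo ketone A4, in which unit 2 is complete and O1 carries a CH2–ring B group. Forward key step: Rh2(S-PTTL)4 (divalent rhodium) releases N2 from A4 and the carbenoid at C3 inserts into a benzylic C–H bond next to O1, closing ring C and giving the protected target A5.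
- For: this is the most convergent plan. Both flavanone units are finished before the key step, the key step creates both stereocentres of unit 1 and delivers the full skeleton with the C4 ketone, and only deprotection follows. In convergence and brevity of the end game it is clearly stronger.
- Against: the carbenoid sits between a ketone and a ring D carbon flanked by two oxygens. Attack of these neighbouring ether oxygens on the carbenoid (oxonium ylide, then rearrangement) and addition to the electron-rich rings compete with the six-membered C–H insertion, which is less favoured than the five-membered mode on which the cis-selective precedent rests. The catalyst must also override the existing C2'' centre, and the diazo group has to be installed on a very hindered deoxybenzoin.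
- Comparison: the chosen route gives up convergence but replaces a selectivity among insertion, ylide and cyclopropanation paths by an aldol reaction of predictable sense, and ring C is closed without creating a stereocentre.

**Alternative 3:** Disconnection: O1–C2, leading to the (Z)-allylic alcohol A6. Forward key step: a chiral BINOL-derived N-triflyl phosphoramide ionizes A6 and the ring A phenol closes on C2 within the chiral ion pair, giving the 2H-chromene A7. Hydroboration–oxidation of C3=C4 from the face opposite ring B would then set C3 cis to C2 and place the hydroxyl at C4.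
- For: it is short, uses flat precursors, avoids alkynyl ethers, and the hydroboration delivers exactly the C4 carbinol that the chosen route also wants. On step economy it is at least as good.
- Against: the cation from A6 is stabilized by three electron-rich aryl groups. Such a long-lived, loosely paired cation is a poor partner for ion-pair control, and A7 can re-ionize at C2 under the same acid and lose its configuration. Hydroboration of a trisubstituted alkene bearing a doubly ortho-substituted aryl group on C3 will be slow, and its facial bias rests on one remote aryl group. The (Z) geometry of A6 has to be secured as well.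
- Comparison: the chosen route takes its absolute configuration from a covalently bound auxiliary and never passes through a compound that can ionize at C2 under acid.

Key step: step 14

## Route

Step 1
Reactants: 1 3,5-bis(benzyloxy)phenol
Product: 2 1,3-bis(benzyloxy)-5-(SEM-oxy)benzene
Conditions: NaH, SEMCl, DMF, 0 °C → rt
Reagents that add atoms: 2-(trimethylsilyl)ethoxymethyl chloride, C[Si](C)(C)CCOCCl
Why: Williamson-type O-alkylation of the sodium phenoxide by the chloromethyl ether; 1 has a single hydroxyl group, so no selectivity is needed.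

Step 2
Reactants: 2 1,3-bis(benzyloxy)-5-(SEM-oxy)benzene; 3 oxirane
Product: 5 2-[2,4-bis(benzyloxy)-6-(SEM-oxy)phenyl]ethan-1-ol, via aryllithium 4 (not isolated)
Conditions: n-BuLi, THF, 0 °C; then 3, −78 °C → rt; H2O
Reagents that add atoms: none
Why: Directed ortho-metalation: the acetal oxygens of the SEM group hold the base next to the two equivalent positions flanked by OSEM and OBn, which should be deprotonated in preference to the position between the two benzyl ethers; aryllithium 4 then opens oxirane by SN2 attack. The hindered aryl–CH2 bond (later C3–C8'') is thus made on a simple arene.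

Step 3
Reactants: 5 2-[2,4-bis(benzyloxy)-6-(SEM-oxy)phenyl]ethan-1-ol
Product: 7 2-[2,4-bis(benzyloxy)-6-(SEM-oxy)phenyl]acetic acid, via arylacetaldehyde 6 (not isolated)
Conditions: TEMPO (20 mol %), PhI(OAc)2 (2.2 equiv), MeCN/H2O 1:1, rt
Reagents that add atoms: water, O
Why: Oxoammonium (TEMPO) oxidation with PhI(OAc)2 as terminal oxidant takes the primary alcohol to aldehyde 6, whose hydrate is oxidized on to the acid in the wet medium. No chlorine-based oxidant is present, so the electron-rich ring and the ethers should be left alone.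

Step 4
Reactants: 7 2-[2,4-bis(benzyloxy)-6-(SEM-oxy)phenyl]acetic acid; 8 (4R)-4-benzyl-1,3-oxazolidin-2-one
Product: 10 (4R)-4-benzyl-3-{2-[2,4-bis(benzyloxy)-6-(SEM-oxy)phenyl]acetyl}-1,3-oxazolidin-2-one, via mixed pivalic anhydride 9 (not isolated)
Conditions: t-BuCOCl, Et3N, THF, −20 °C; then 8, LiCl, rt
Reagents that add atoms: none
Why: The acid is activated as the mixed pivalic anhydride and the oxazolidinone, activated by LiCl/Et3N, is N-acylated at the less hindered arylacetyl carbonyl (standard one-pot imide formation).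

Step 5
Reactants: 10 (4R)-4-benzyl-3-{2-[2,4-bis(benzyloxy)-6-(SEM-oxy)phenyl]acetyl}-1,3-oxazolidin-2-one; 11 3,4-bis(benzyloxy)benzaldehyde
Product: 13 (4R)-4-benzyl-3-[(2R,3R)-3-ArB-2-ArD-3-hydroxypropanoyl]-1,3-oxazolidin-2-one, via boron enolate 12 (not isolated)
Conditions: Bu2BOTf, i-Pr2NEt, CH2Cl2, −78 → 0 °C; then 11, −78 → 0 °C; pH 7 buffer, MeOH, H2O2, 0 °C
Reagents that add atoms: none
Why: Evans syn-aldol reaction: the (Z)-boron enolate 12 reacts through a Zimmerman–Traxler chair with the aldehyde on the enolate face away from the benzyl group of the (R)-auxiliary (dipole-opposed conformation). This sets C3 (R) and C2 (R) of unit 1 together, as the syn pair that becomes cis-2,3 after ring closure.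

Step 6
Reactants: 13 (4R)-4-benzyl-3-[(2R,3R)-3-ArB-2-ArD-3-hydroxypropanoyl]-1,3-oxazolidin-2-one
Product: 14 (1R,2S)-1-ArB-2-ArD-propane-1,3-diol
Conditions: LiBH4, MeOH (1 equiv), THF, 0 °C
Reagents that add atoms: none
Why: LiBH4 reduces the lithium-chelated exocyclic imide carbonyl selectively and releases the auxiliary for recovery; the transient aldehyde is reduced at once, so C3 should not epimerize.

Step 7
Reactants: 14 (1R,2S)-1-ArB-2-ArD-propane-1,3-diol
Product: 15 (1R,2S)-1-ArB-2-ArD-3-(TBDPS-oxy)propan-1-ol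
Conditions: TBDPSCl, imidazole, CH2Cl2, 0 °C
Reagents that add atoms: tert-butyl(chloro)diphenylsilane, CC(C)(C)[Si](Cl)(c1ccccc1)c1ccccc1
Why: The bulky silyl chloride reacts at the primary hydroxyl only. TBDPS is chosen over TBS because it resists O-to-O migration under the KH of step 8 and survives n-BuLi.

Step 8
Reactants: 15 (1R,2S)-1-ArB-2-ArD-3-(TBDPS-oxy)propan-1-ol; 16 trichloroethylene
Product: 19 tert-butyl{[(2S,3R)-3-ArB-2-ArD-3-(ethynyloxy)propyl]oxy}diphenylsilane, via dichlorovinyl ether 17 (not isolated), via lithium alkynyl ether 18 (not isolated)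
Conditions: KH, THF, 0 °C; 16, −50 °C → rt; then n-BuLi (2.5 equiv), −78 → −40 °C; MeOH, −78 °C
Reagents that add atoms: none
Why: The potassium alkoxide adds to dichloroacetylene (made in the flask from 16) to give the (E)-dichlorovinyl ether 17; n-BuLi then eliminates HCl and exchanges the remaining chlorine to give 18, which is protonated to the terminal ynol ether. The C2–O bond is never broken, so the configuration is kept. Everything is run at or below room temperature because secondary benzylic alkynyl ethers rearrange or lose ketene on heating.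

Step 9
Reactants: 19 tert-butyl{[(2S,3R)-3-ArB-2-ArD-3-(ethynyloxy)propyl]oxy}diphenylsilane
Product: 20 (2S,3R)-3-ArB-2-ArD-3-(ethynyloxy)propan-1-ol
Conditions: TBAF, THF, 0 °C
Reagents that add atoms: none
Why: Fluoride cleaves the primary silyl ether at 0 °C, whereas the aryl SEM ether needs much harsher fluoride treatment. No acid is used, since acids add to ynol ethers.

Step 10
Reactants: 20 (2S,3R)-3-ArB-2-ArD-3-(ethynyloxy)propan-1-ol
Product: 21 (2R,3R)-3-ArB-2-ArD-3-(ethynyloxy)propanal
Conditions: Dess–Martin periodinane, NaHCO3, CH2Cl2, 0 °C; used crude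
Reagents that add atoms: none
Why: Buffered Dess–Martin oxidation gives the aldehyde without free acid (which would add to the ynol ether) and without soluble base (which could epimerize the α-aryl centre C3 or eliminate the ynolate). The aldehyde is used at once without chromatography.

Step 11
Reactants: 22 benzyl alcohol; 16 trichloroethylene
Product: 25 benzyl ethynyl ether, via benzyl dichlorovinyl ether 23 (not isolated), via lithium (benzyloxy)acetylide 24 (not isolated)
Conditions: KH, THF, 0 °C; 16, −50 °C → rt; then n-BuLi (2.5 equiv), −78 → −40 °C; MeOH, −78 °C; kept as a cold solution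
Reagents that add atoms: none
Why: The same ynol ether synthesis as in step 8, on a simple primary alcohol. 25 is stored cold in solution because benzyl alkynyl ethers rearrange sigmatropically on warming.

Step 12
Reactants: 21 (2R,3R)-3-ArB-2-ArD-3-(ethynyloxy)propanal; 25 benzyl ethynyl ether
Product: 27 (1R,2S)-5-(benzyloxy)-1-ArB-2-ArD-1-(ethynyloxy)pent-4-yn-3-ol (both C3 epimers), via (benzyloxy)ethynylmagnesium bromide 26 (not isolated)
Conditions: 25 (2.2 equiv), EtMgBr (2.0 equiv), THF, 0 °C; then 21, −40 → 0 °C; H2O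
Reagents that add atoms: none
Why: Grignard alkynylation: EtMgBr deprotonates the terminal ynol ether to the alkynylmagnesium bromide 26 (the benzyl counterpart of ethoxyethynylmagnesium bromide), which adds to the aldehyde carbonyl and forms the C4–C4a bond. Being far less basic than a lithium acetylide, 26 should neither enolize the α-aryl aldehyde (epimerization at C3) nor expel the β-ynolate, and the slight excess of 25 over EtMgBr leaves no free alkyl Grignard reagent. A Felkin–Anh approach anti to the bulky ring D aryl should favour one epimer at the new carbinol, but both are carried on because this carbon becomes a carbonyl in step 19.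

Step 13
Reactants: 27 (1R,2S)-5-(benzyloxy)-1-ArB-2-ArD-1-(ethynyloxy)pent-4-yn-3-ol
Product: 28 (4R,5R)-1-(benzyloxy)-5-ArB-4-ArD-5-(ethynyloxy)-3-(TBS-oxy)pent-1-yne (both C3 epimers)
Conditions: TBSCl, imidazole, DMAP (cat.), DMF, rt
Reagents that add atoms: tert-butyl(chloro)dimethylsilane, CC(C)(C)[Si](C)(C)Cl
Why: Silylation of the propargylic alcohol under mild conditions (no silyl triflate, which could attack the electron-rich alkynes) masks C4 as a group that neither ionizes nor acidifies C3 and that lasts until step 17.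

Step 14
Reactants: 28 (4R,5R)-1-(benzyloxy)-5-ArB-4-ArD-5-(ethynyloxy)-3-(TBS-oxy)pent-1-yne; 25 benzyl ethynyl ether
Product: 29 (2R,3R)-5,7-bis(benzyloxy)-2-ArB-3-ArD-4-(TBS-oxy)chromane (cis-2,3; both C4 epimers)
Conditions: [Rh(cod)2]BF4 (10 mol %), rac-BINAP (10 mol %), H2 then Ar, CH2Cl2, rt; 25 (4 equiv), slow addition of 28
Reagents that add atoms: none
Why: After hydrogen has stripped the cod ligands, the cationic monovalent rhodium–BINAP fragment binds the two tethered triple bonds of 28 and couples them oxidatively; this forms C4a–C8a and a trivalent rhodacyclopentadiene whose fused six-membered ring (C8a, O1, C2, C3, C4, C4a) is ring C, closed as the tether ring of a 1,7-diyne. Alkyne 25 then coordinates and inserts into the Rh–C8 bond (forming C7–C8), and reductive elimination from the seven-membered rhodacycle forms C5–C6 and closes ring A as a new benzene ring while returning monovalent rhodium. The closest known reaction type is the cationic rhodium/bisphosphine-catalysed [2+2+2] cycloaddition of tethered diynes with terminal alkynes to fused benzenes, which accepts alkynyl ethers; the use of three of them at once is the stretch. No stereocentre is created: C2 and C3 are sp3 tether atoms without acidic hydrogen as long as C4 is a silylated carbinol, so the syn relationship from step 5 should become cis-2,3 unchanged, and both C4 epimers should react alike. Two selectivities are needed. Cross-coupling over homo-coupling is secured by the intramolecular first step, which the three substituents on the tether favour, by slow addition of 28 and by an excess of 25. The orientation of 25 is secured by the unsymmetrical rhodacycle: its C5 terminus carries a benzyloxy group and its C8 terminus only hydrogen, so the oxygen-bearing carbon of 25 should bond to C8, away from the C5 oxygen, and the three oxygens end 1,3,5. Room temperature and a neutral aprotic medium are kept because benzylic alkynyl ethers rearrange on heating and hydrate with acid.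

Step 15
Reactants: 30 4-(benzyloxy)benzaldehyde; 31 N-methoxy-N-methyl-2-(triphenyl-λ5-phosphanylidene)acetamide
Product: 32 (2E)-3-[4-(benzyloxy)phenyl]-N-methoxy-N-methylprop-2-enamide
Conditions: CH2Cl2, 40 °C
Reagents that add atoms: none
Why: Wittig reaction of the stabilized ylide with an aryl aldehyde, which should give the (E)-enamide.

Step 16
Reactants: 29 (2R,3R)-5,7-bis(benzyloxy)-2-ArB-3-ArD-4-(TBS-oxy)chromane; 32 (2E)-3-[4-(benzyloxy)phenyl]-N-methoxy-N-methylprop-2-enamide
Product: 34 (2E)-3-[4-(benzyloxy)phenyl]-1-{4,6-bis(benzyloxy)-3-[(2R,3R)-5,7-bis(benzyloxy)-2-ArB-4-(TBS-oxy)chroman-3-yl]-2-(SEM-oxy)phenyl}prop-2-en-1-one, via ring D aryllithium 33 (not isolated)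
Conditions: n-BuLi, THF, −20 → 0 °C; then 32, −78 → 0 °C; H2O
Reagents that add atoms: none
Why: SEM-directed ortho-lithiation at the only free position next to the SEM ether of ring D (between OSEM and OBn), then 1,2-addition of 33 to the Weinreb amide; the chelated tetrahedral adduct stops over-addition and collapses to the enone on work-up, forming the C4a''–C4'' bond. C2 and C3 carry no acidic hydrogen while C4 is a silyl ether.

Step 17
Reactants: 34 (2E)-3-[4-(benzyloxy)phenyl]-1-{4,6-bis(benzyloxy)-3-[(2R,3R)-5,7-bis(benzyloxy)-2-ArB-4-(TBS-oxy)chroman-3-yl]-2-(SEM-oxy)phenyl}prop-2-en-1-one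
Product: 35 (2E)-3-[4-(benzyloxy)phenyl]-1-{4,6-bis(benzyloxy)-3-[(2R,3S)-5,7-bis(benzyloxy)-2-ArB-4-hydroxychroman-3-yl]-2-hydroxyphenyl}prop-2-en-1-one (both C4 epimers; the C3 descriptor changes with the free hydroxyl, the arrangement does not)
Conditions: TBAF (excess), THF/DMPU, 50 °C; pH 7 buffer, 0 °C; silica deactivated with Et3N
Reagents that add atoms: none
Why: Fluoride removes the TBS ether and fragments the SEM group (to Me3SiF, ethene and formaldehyde), helped by the ortho acyl group that makes the phenoxide a good leaving group. In the strongly basic medium the chalcone should stay open as its phenoxide, as in a Claisen–Schmidt condensation, and cold neutral work-up should deliver 35 before uncatalysed ring closure sets in.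

Step 18
Reactants: 35 (2E)-3-[4-(benzyloxy)phenyl]-1-{4,6-bis(benzyloxy)-3-[(2R,3S)-5,7-bis(benzyloxy)-2-ArB-4-hydroxychroman-3-yl]-2-hydroxyphenyl}prop-2-en-1-one
Product: 36 (2S)-5,7-bis(benzyloxy)-2-[4-(benzyloxy)phenyl]-8-[(2R,3S)-5,7-bis(benzyloxy)-2-ArB-4-hydroxychroman-3-yl]chroman-4-one (both C4 epimers of the carbinol)
Conditions: quinidine- or quinine-derived bifunctional thiourea [9-amino(9-deoxy)epi-alkaloid N'-3,5-bis(trifluoromethyl)phenyl thiourea] (20 mol %; whichever pseudoenantiomer leads to S at C2''), PhMe, 0 °C → rt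
Reagents that add atoms: none
Why: Intramolecular oxa-Michael addition (6-endo-trig) of the C8a'' phenol to the enone under bifunctional catalysis: the quinuclidine nitrogen deprotonates the phenol and the thiourea binds the carbonyl, so the phenoxide is delivered to one face of the double bond and C2'' is set by the catalyst. Only one phenol is free, so only the 8''-linked flavanone can form, and the C2'' epimers are diastereomers that can be separated.

Step 19
Reactants: 36 (2S)-5,7-bis(benzyloxy)-2-[4-(benzyloxy)phenyl]-8-[(2R,3S)-5,7-bis(benzyloxy)-2-ArB-4-hydroxychroman-3-yl]chroman-4-one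
Product: 37 (2R,3R)-5,7-bis(benzyloxy)-2-ArB-3-{(2S)-5,7-bis(benzyloxy)-2-[4-(benzyloxy)phenyl]-4-oxochroman-8-yl}chroman-4-one
Conditions: Dess–Martin periodinane, NaHCO3, CH2Cl2, 0 °C → rt
Reagents that add atoms: none
Why: Buffered Dess–Martin oxidation of the hindered benzylic carbinol converts both C4 epimers into one ketone under neutral conditions. No phenol is free at this stage and no base is present that could epimerize C3 once it has become acidic.

Step 20
Reactants: 37 (2R,3R)-5,7-bis(benzyloxy)-2-ArB-3-{(2S)-5,7-bis(benzyloxy)-2-[4-(benzyloxy)phenyl]-4-oxochroman-8-yl}chroman-4-one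
Product: 38 (2R,3R)-2-(3,4-dihydroxyphenyl)-5,7-dihydroxy-3-[(2S)-5,7-dihydroxy-2-(4-hydroxyphenyl)-4-oxochroman-8-yl]chroman-4-one (CNP0105436.1)
Conditions: H2 (1 atm), Pd/C (10 wt %), EtOAc/MeOH, rt
Reagents that add atoms: none
Why: Hydrogenolysis of all seven benzyl ethers over palladium on carbon in a neutral medium, so that no acid or base touches the cis-2,3 flavanone or C2''.

## Compound list

1 | 3,5-bis(benzyloxy)phenol | Oc1cc(OCc2ccccc2)cc(OCc2ccccc2)c1 | starting material
2 | 1,3-bis(benzyloxy)-5-(SEM-oxy)benzene | C[Si](C)(C)CCOCOc1cc(OCc2ccccc2)cc(OCc2ccccc2)c1 | intermediate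
3 | oxirane | C1CO1 | starting material
4 | 2,4-bis(benzyloxy)-6-(SEM-oxy)phenyllithium | [Li]c1c(OCOCC[Si](C)(C)C)cc(OCc2ccccc2)cc1OCc1ccccc1 | intermediate
5 | 2-[2,4-bis(benzyloxy)-6-(SEM-oxy)phenyl]ethan-1-ol | OCCc1c(OCOCC[Si](C)(C)C)cc(OCc2ccccc2)cc1OCc1ccccc1 | intermediate
6 | 2-[2,4-bis(benzyloxy)-6-(SEM-oxy)phenyl]acetaldehyde | O=CCc1c(OCOCC[Si](C)(C)C)cc(OCc2ccccc2)cc1OCc1ccccc1 | intermediate
7 | 2-[2,4-bis(benzyloxy)-6-(SEM-oxy)phenyl]acetic acid | OC(=O)Cc1c(OCOCC[Si](C)(C)C)cc(OCc2ccccc2)cc1OCc1ccccc1 | intermediate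
8 | (4R)-4-benzyl-1,3-oxazolidin-2-one | O=C1N[C@H](Cc2ccccc2)CO1 | starting material
9 | 2-[2,4-bis(benzyloxy)-6-(SEM-oxy)phenyl]acetic pivalic anhydride | CC(C)(C)C(=O)OC(=O)Cc1c(OCOCC[Si](C)(C)C)cc(OCc2ccccc2)cc1OCc1ccccc1 | intermediate
10 | (4R)-4-benzyl-3-{2-[2,4-bis(benzyloxy)-6-(SEM-oxy)phenyl]acetyl}-1,3-oxazolidin-2-one | O=C(Cc1c(OCOCC[Si](C)(C)C)cc(OCc2ccccc2)cc1OCc1ccccc1)N1C(=O)OC[C@H]1Cc1ccccc1 | intermediate
11 | 3,4-bis(benzyloxy)benzaldehyde | O=Cc1ccc(OCc2ccccc2)c(OCc2ccccc2)c1 | starting material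
12 | (4R)-4-benzyl-3-[(1Z)-2-ArD-1-[(dibutylboranyl)oxy]ethenyl]-1,3-oxazolidin-2-one | CCCCB(CCCC)O/C(=C\c1c(OCOCC[Si](C)(C)C)cc(OCc2ccccc2)cc1OCc1ccccc1)N1C(=O)OC[C@H]1Cc1ccccc1 | intermediate
13 | (4R)-4-benzyl-3-[(2R,3R)-3-ArB-2-ArD-3-hydroxypropanoyl]-1,3-oxazolidin-2-one | C[Si](C)(C)CCOCOc1cc(OCc2ccccc2)cc(OCc2ccccc2)c1[C@@H](C(=O)N1C(=O)OC[C@H]1Cc1ccccc1)[C@@H](O)c1ccc(OCc2ccccc2)c(OCc2ccccc2)c1 | intermediate
14 | (1R,2S)-1-ArB-2-ArD-propane-1,3-diol | C[Si](C)(C)CCOCOc1cc(OCc2ccccc2)cc(OCc2ccccc2)c1[C@@H](CO)[C@@H](O)c1ccc(OCc2ccccc2)c(OCc2ccccc2)c1 | intermediate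
15 | (1R,2S)-1-ArB-2-ArD-3-(TBDPS-oxy)propan-1-ol | C[Si](C)(C)CCOCOc1cc(OCc2ccccc2)cc(OCc2ccccc2)c1[C@@H](CO[Si](c1ccccc1)(c1ccccc1)C(C)(C)C)[C@@H](O)c1ccc(OCc2ccccc2)c(OCc2ccccc2)c1 | intermediate
16 | trichloroethylene | ClC=C(Cl)Cl | starting material
17 | tert-butyl{[(2S,3R)-3-ArB-2-ArD-3-{[(E)-1,2-dichloroethenyl]oxy}propyl]oxy}diphenylsilane | C[Si](C)(C)CCOCOc1cc(OCc2ccccc2)cc(OCc2ccccc2)c1[C@@H](CO[Si](c1ccccc1)(c1ccccc1)C(C)(C)C)[C@@H](O/C(Cl)=C\Cl)c1ccc(OCc2ccccc2)c(OCc2ccccc2)c1 | intermediate
18 | lithium 2-[(1R,2S)-1-ArB-2-ArD-3-(TBDPS-oxy)propoxy]ethyn-1-ide | C[Si](C)(C)CCOCOc1cc(OCc2ccccc2)cc(OCc2ccccc2)c1[C@@H](CO[Si](c1ccccc1)(c1ccccc1)C(C)(C)C)[C@@H](OC#C[Li])c1ccc(OCc2ccccc2)c(OCc2ccccc2)c1 | intermediate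
19 | tert-butyl{[(2S,3R)-3-ArB-2-ArD-3-(ethynyloxy)propyl]oxy}diphenylsilane | C[Si](C)(C)CCOCOc1cc(OCc2ccccc2)cc(OCc2ccccc2)c1[C@@H](CO[Si](c1ccccc1)(c1ccccc1)C(C)(C)C)[C@@H](OC#C)c1ccc(OCc2ccccc2)c(OCc2ccccc2)c1 | intermediate
20 | (2S,3R)-3-ArB-2-ArD-3-(ethynyloxy)propan-1-ol | C[Si](C)(C)CCOCOc1cc(OCc2ccccc2)cc(OCc2ccccc2)c1[C@@H](CO)[C@@H](OC#C)c1ccc(OCc2ccccc2)c(OCc2ccccc2)c1 | intermediate
21 | (2R,3R)-3-ArB-2-ArD-3-(ethynyloxy)propanal | C[Si](C)(C)CCOCOc1cc(OCc2ccccc2)cc(OCc2ccccc2)c1[C@@H](C=O)[C@@H](OC#C)c1ccc(OCc2ccccc2)c(OCc2ccccc2)c1 | intermediate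
22 | benzyl alcohol | OCc1ccccc1 | starting material
23 | benzyl (E)-1,2-dichloroethenyl ether | Cl/C=C(/Cl)OCc1ccccc1 | intermediate
24 | lithium 2-(benzyloxy)ethyn-1-ide | [Li]C#COCc1ccccc1 | intermediate
25 | benzyl ethynyl ether | C#COCc1ccccc1 | intermediate
26 | (benzyloxy)ethynylmagnesium bromide | Br[Mg]C#COCc1ccccc1 | intermediate
27 | (1R,2S)-5-(benzyloxy)-1-ArB-2-ArD-1-(ethynyloxy)pent-4-yn-3-ol, both C3 epimers | C[Si](C)(C)CCOCOc1cc(OCc2ccccc2)cc(OCc2ccccc2)c1[C@@H](C(O)C#COCc1ccccc1)[C@@H](OC#C)c1ccc(OCc2ccccc2)c(OCc2ccccc2)c1 | intermediate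
28 | (4R,5R)-1-(benzyloxy)-5-ArB-4-ArD-5-(ethynyloxy)-3-(TBS-oxy)pent-1-yne, both C3 epimers | C[Si](C)(C)CCOCOc1cc(OCc2ccccc2)cc(OCc2ccccc2)c1[C@@H](C(O[Si](C)(C)C(C)(C)C)C#COCc1ccccc1)[C@@H](OC#C)c1ccc(OCc2ccccc2)c(OCc2ccccc2)c1 | intermediate
29 | (2R,3R)-5,7-bis(benzyloxy)-2-ArB-3-ArD-4-(TBS-oxy)chromane, cis-2,3, both C4 epimers | C[Si](C)(C)CCOCOc1cc(OCc2ccccc2)cc(OCc2ccccc2)c1[C@H]1C(O[Si](C)(C)C(C)(C)C)c2c(OCc3ccccc3)cc(OCc3ccccc3)cc2O[C@H]1c1ccc(OCc2ccccc2)c(OCc2ccccc2)c1 | intermediate
30 | 4-(benzyloxy)benzaldehyde | O=Cc1ccc(OCc2ccccc2)cc1 | starting material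
31 | N-methoxy-N-methyl-2-(triphenyl-λ5-phosphanylidene)acetamide | CON(C)C(=O)C=P(c1ccccc1)(c1ccccc1)c1ccccc1 | starting material
32 | (2E)-3-[4-(benzyloxy)phenyl]-N-methoxy-N-methylprop-2-enamide | CON(C)C(=O)/C=C/c1ccc(OCc2ccccc2)cc1 | intermediate
33 | ring D aryllithium of 29 (lithium on the carbon between OSEM and OBn) | C[Si](C)(C)CCOCOc1c([Li])c(OCc2ccccc2)cc(OCc2ccccc2)c1[C@H]1C(O[Si](C)(C)C(C)(C)C)c2c(OCc3ccccc3)cc(OCc3ccccc3)cc2O[C@H]1c1ccc(OCc2ccccc2)c(OCc2ccccc2)c1 | intermediate
34 | (2E)-3-[4-(benzyloxy)phenyl]-1-{4,6-bis(benzyloxy)-3-[(2R,3R)-5,7-bis(benzyloxy)-2-ArB-4-(TBS-oxy)chroman-3-yl]-2-(SEM-oxy)phenyl}prop-2-en-1-one | C[Si](C)(C)CCOCOc1c(C(=O)/C=C/c2ccc(OCc3ccccc3)cc2)c(OCc2ccccc2)cc(OCc2ccccc2)c1[C@H]1C(O[Si](C)(C)C(C)(C)C)c2c(OCc3ccccc3)cc(OCc3ccccc3)cc2O[C@H]1c1ccc(OCc2ccccc2)c(OCc2ccccc2)c1 | intermediate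
35 | (2E)-3-[4-(benzyloxy)phenyl]-1-{4,6-bis(benzyloxy)-3-[(2R,3S)-5,7-bis(benzyloxy)-2-ArB-4-hydroxychroman-3-yl]-2-hydroxyphenyl}prop-2-en-1-one | Oc1c(C(=O)/C=C/c2ccc(OCc3ccccc3)cc2)c(OCc2ccccc2)cc(OCc2ccccc2)c1[C@H]1C(O)c2c(OCc3ccccc3)cc(OCc3ccccc3)cc2O[C@H]1c1ccc(OCc2ccccc2)c(OCc2ccccc2)c1 | intermediate
36 | (2S)-5,7-bis(benzyloxy)-2-[4-(benzyloxy)phenyl]-8-[(2R,3S)-5,7-bis(benzyloxy)-2-ArB-4-hydroxychroman-3-yl]chroman-4-one | O=C1C[C@@H](c2ccc(OCc3ccccc3)cc2)Oc2c1c(OCc1ccccc1)cc(OCc1ccccc1)c2[C@H]1C(O)c2c(OCc3ccccc3)cc(OCc3ccccc3)cc2O[C@H]1c1ccc(OCc2ccccc2)c(OCc2ccccc2)c1 | intermediate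
37 | (2R,3R)-5,7-bis(benzyloxy)-2-ArB-3-{(2S)-5,7-bis(benzyloxy)-2-[4-(benzyloxy)phenyl]-4-oxochroman-8-yl}chroman-4-one | O=C1C[C@@H](c2ccc(OCc3ccccc3)cc2)Oc2c1c(OCc1ccccc1)cc(OCc1ccccc1)c2[C@H]1C(=O)c2c(OCc3ccccc3)cc(OCc3ccccc3)cc2O[C@H]1c1ccc(OCc2ccccc2)c(OCc2ccccc2)c1 | intermediate
38 | (2R,3R)-2-(3,4-dihydroxyphenyl)-5,7-dihydroxy-3-[(2S)-5,7-dihydroxy-2-(4-hydroxyphenyl)-4-oxochroman-8-yl]chroman-4-one | O=C1C[C@@H](c2ccc(O)cc2)Oc2c1c(O)cc(O)c2[C@H]1C(=O)c2c(O)cc(O)cc2O[C@H]1c1ccc(O)c(O)c1 | target

## Step count and least certain steps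

Total step count: 20. Longest linear sequence: 18 steps (steps 1–10, 12–14 and 16–20, starting from 1); steps 11 and 15 are one-step side branches.

**Step 14 (key step).** The most likely failure is that the third alkyne is not taken up in the wanted way. Homotrimerization of 25, dimerization of 28, or loss of the two benzylic-type alkynyl ethers by sigmatropic shift or hydration on the cationic metal may outrun the cross-cycloaddition, since a 1,7-diyne cyclizes more slowly on rhodium than a 1,6-diyne. Insertion of 25 with the opposite orientation would place oxygen at C6.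
Fallback, from 15 back to 29, building ring A from a preformed arene: Pd-catalysed C–O coupling of the secondary alcohol 15 with 1-bromo-3,5-bis(benzyloxy)benzene ([(allyl)PdCl]2, a bulky di-tert-butyl biaryl phosphine, Cs2CO3, toluene, 90 °C; the C2–O bond is not broken, so C2 is retained) should give the 3,5-bis(benzyloxy)phenyl ether F1. TBAF then frees the primary alcohol F2, and TEMPO/PhI(OAc)2 in wet MeCN gives the acid F3. Intramolecular Friedel–Crafts acylation through the mixed trifluoroacetic anhydride ((CF3CO)2O, CH2Cl2, 0 °C) should close ring C onto the trioxygenated ring to give the cis chromanone F4 (the six-membered closure onto the far more electron-rich ring A should win over indanone formation on ring B). F4 is reduced at once with NaBH4 to the chromanol F5, and TBSCl/imidazole returns to 29.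

**Step 8.** The most likely failures are incomplete addition of the hindered secondary alkoxide to dichloroacetylene, migration of the silyl group to the secondary oxygen under KH, and competing metalation of ring D by n-BuLi.
Fallback, from 15 back to 19, building the alkyne from a one-carbon ester: formylation of 15 (acetic formic anhydride, pyridine) gives the formate F6; dibromomethylenation of the formyl group (CBr4, PPh3, CH2Cl2) gives the 2,2-dibromovinyl ether F7; n-BuLi (2.2 equiv, THF, −78 °C) converts F7 into 18, and methanol gives 19.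

**Step 16.** The most likely failure is deprotonation at the wrong site: the ring A positions between two oxygens, the position of ring D between its two benzyl ethers, or a benzylic CH2 followed by Wittig rearrangement.
Fallback, from 29 back to 35, using a free phenol to direct the new carbon: MgBr2·OEt2 in Et2O/MeNO2 should cleave only the SEM ether to give the phenol F8. Magnesium-mediated ortho-formylation (MgCl2, Et3N, paraformaldehyde, THF, reflux) attacks only the carbon next to the phenol and gives the salicylaldehyde F9. MeMgBr gives the 1-arylethanol F10, and MnO2 gives the 2-hydroxyacetophenone F11. Claisen–Schmidt condensation with 30 (KOH, EtOH, rt) gives the TBS-protected hydroxychalcone F12, and TBAF at room temperature gives 35.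

**Step 18.** The most likely failure is poor facial selectivity at C2'', because the enone is not activated and the bulky unit 1 sits next to the reacting phenol, together with slow erosion by the reversible ring opening under the basic catalyst.
Fallback, from 35 back to 36, replacing catalyst control by separation and recycling: uncatalysed ring closure (NaOAc, EtOH, 60 °C) gives 36 together with its C2'' epimer F13. The two diastereomers are separated by chromatography, and F13 is returned to the same conditions, where it re-opens to 35 and closes again, until the material has converged on 36.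

## Further compounds

F1 | step 14 | tert-butyl{[(2S,3R)-3-ArB-2-ArD-3-[3,5-bis(benzyloxy)phenoxy]propyl]oxy}diphenylsilane | C[Si](C)(C)CCOCOc1cc(OCc2ccccc2)cc(OCc2ccccc2)c1[C@@H](CO[Si](c1ccccc1)(c1ccccc1)C(C)(C)C)[C@@H](Oc1cc(OCc2ccccc2)cc(OCc2ccccc2)c1)c1ccc(OCc2ccccc2)c(OCc2ccccc2)c1
F2 | step 14 | (2S,3R)-3-ArB-2-ArD-3-[3,5-bis(benzyloxy)phenoxy]propan-1-ol | C[Si](C)(C)CCOCOc1cc(OCc2ccccc2)cc(OCc2ccccc2)c1[C@@H](CO)[C@@H](Oc1cc(OCc2ccccc2)cc(OCc2ccccc2)c1)c1ccc(OCc2ccccc2)c(OCc2ccccc2)c1
F3 | step 14 | (2R,3R)-3-ArB-2-ArD-3-[3,5-bis(benzyloxy)phenoxy]propanoic acid | C[Si](C)(C)CCOCOc1cc(OCc2ccccc2)cc(OCc2ccccc2)c1[C@@H](C(=O)O)[C@@H](Oc1cc(OCc2ccccc2)cc(OCc2ccccc2)c1)c1ccc(OCc2ccccc2)c(OCc2ccccc2)c1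
F4 | step 14 | (2R,3R)-5,7-bis(benzyloxy)-2-ArB-3-ArD-chroman-4-one | C[Si](C)(C)CCOCOc1cc(OCc2ccccc2)cc(OCc2ccccc2)c1[C@H]1C(=O)c2c(OCc3ccccc3)cc(OCc3ccccc3)cc2O[C@H]1c1ccc(OCc2ccccc2)c(OCc2ccccc2)c1
F5 | step 14 | (2R,3S)-5,7-bis(benzyloxy)-2-ArB-3-ArD-chroman-4-ol (C4 as formed by hydride addition) | C[Si](C)(C)CCOCOc1cc(OCc2ccccc2)cc(OCc2ccccc2)c1[C@H]1C(O)c2c(OCc3ccccc3)cc(OCc3ccccc3)cc2O[C@H]1c1ccc(OCc2ccccc2)c(OCc2ccccc2)c1
F6 | step 8 | (1R,2S)-1-ArB-2-ArD-3-(TBDPS-oxy)propyl formate | C[Si](C)(C)CCOCOc1cc(OCc2ccccc2)cc(OCc2ccccc2)c1[C@@H](CO[Si](c1ccccc1)(c1ccccc1)C(C)(C)C)[C@@H](OC=O)c1ccc(OCc2ccccc2)c(OCc2ccccc2)c1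
F7 | step 8 | tert-butyl{[(2S,3R)-3-ArB-2-ArD-3-[(2,2-dibromoethenyl)oxy]propyl]oxy}diphenylsilane | C[Si](C)(C)CCOCOc1cc(OCc2ccccc2)cc(OCc2ccccc2)c1[C@@H](CO[Si](c1ccccc1)(c1ccccc1)C(C)(C)C)[C@@H](OC=C(Br)Br)c1ccc(OCc2ccccc2)c(OCc2ccccc2)c1
F8 | step 16 | 3,5-bis(benzyloxy)-2-[(2R,3R)-5,7-bis(benzyloxy)-2-ArB-4-(TBS-oxy)chroman-3-yl]phenol | Oc1cc(OCc2ccccc2)cc(OCc2ccccc2)c1[C@H]1C(O[Si](C)(C)C(C)(C)C)c2c(OCc3ccccc3)cc(OCc3ccccc3)cc2O[C@H]1c1ccc(OCc2ccccc2)c(OCc2ccccc2)c1
F9 | step 16 | 4,6-bis(benzyloxy)-3-[(2R,3R)-5,7-bis(benzyloxy)-2-ArB-4-(TBS-oxy)chroman-3-yl]-2-hydroxybenzaldehyde | Oc1c(C=O)c(OCc2ccccc2)cc(OCc2ccccc2)c1[C@H]1C(O[Si](C)(C)C(C)(C)C)c2c(OCc3ccccc3)cc(OCc3ccccc3)cc2O[C@H]1c1ccc(OCc2ccccc2)c(OCc2ccccc2)c1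
F10 | step 16 | 1-{4,6-bis(benzyloxy)-3-[(2R,3R)-5,7-bis(benzyloxy)-2-ArB-4-(TBS-oxy)chroman-3-yl]-2-hydroxyphenyl}ethan-1-ol (both carbinol epimers) | Oc1c(C(C)O)c(OCc2ccccc2)cc(OCc2ccccc2)c1[C@H]1C(O[Si](C)(C)C(C)(C)C)c2c(OCc3ccccc3)cc(OCc3ccccc3)cc2O[C@H]1c1ccc(OCc2ccccc2)c(OCc2ccccc2)c1
F11 | step 16 | 1-{4,6-bis(benzyloxy)-3-[(2R,3R)-5,7-bis(benzyloxy)-2-ArB-4-(TBS-oxy)chroman-3-yl]-2-hydroxyphenyl}ethan-1-one | Oc1c(C(C)=O)c(OCc2ccccc2)cc(OCc2ccccc2)c1[C@H]1C(O[Si](C)(C)C(C)(C)C)c2c(OCc3ccccc3)cc(OCc3ccccc3)cc2O[C@H]1c1ccc(OCc2ccccc2)c(OCc2ccccc2)c1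
F12 | step 16 | (2E)-3-[4-(benzyloxy)phenyl]-1-{4,6-bis(benzyloxy)-3-[(2R,3R)-5,7-bis(benzyloxy)-2-ArB-4-(TBS-oxy)chroman-3-yl]-2-hydroxyphenyl}prop-2-en-1-one | Oc1c(C(=O)/C=C/c2ccc(OCc3ccccc3)cc2)c(OCc2ccccc2)cc(OCc2ccccc2)c1[C@H]1C(O[Si](C)(C)C(C)(C)C)c2c(OCc3ccccc3)cc(OCc3ccccc3)cc2O[C@H]1c1ccc(OCc2ccccc2)c(OCc2ccccc2)c1
F13 | step 18 | (2R)-5,7-bis(benzyloxy)-2-[4-(benzyloxy)phenyl]-8-[(2R,3S)-5,7-bis(benzyloxy)-2-ArB-4-hydroxychroman-3-yl]chroman-4-one (C2'' epimer of 36) | O=C1C[C@H](c2ccc(OCc3ccccc3)cc2)Oc2c1c(OCc1ccccc1)cc(OCc1ccccc1)c2[C@H]1C(O)c2c(OCc3ccccc3)cc(OCc3ccccc3)cc2O[C@H]1c1ccc(OCc2ccccc2)c(OCc2ccccc2)c1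
A1 | alternative 1 | 1-[2,4-bis(benzyloxy)-6-hydroxyphenyl]-3-[3,4-bis(benzyloxy)phenyl]prop-2-yn-1-one | O=C(C#Cc1ccc(OCc2ccccc2)c(OCc2ccccc2)c1)c1c(O)cc(OCc2ccccc2)cc1OCc1ccccc1
A2 | alternative 1 | 1,5-bis(benzyloxy)-2-iodo-3-(methoxymethoxy)benzene | COCOc1cc(OCc2ccccc2)cc(OCc2ccccc2)c1I
A3 | alternative 1 | 5,7-bis(benzyloxy)-2-[3,4-bis(benzyloxy)phenyl]-3-[2,4-bis(benzyloxy)-6-(methoxymethoxy)phenyl]-4H-chromen-4-one | COCOc1cc(OCc2ccccc2)cc(OCc2ccccc2)c1-c1c(-c2ccc(OCc3ccccc3)c(OCc3ccccc3)c2)oc2cc(OCc3ccccc3)cc(OCc3ccccc3)c2c1=O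
A4 | alternative 2 | (2S)-5-(benzyloxy)-2-[4-(benzyloxy)phenyl]-8-{2-[2,4-bis(benzyloxy)-6-{[3,4-bis(benzyloxy)phenyl]methoxy}phenyl]-1-diazo-2-oxoethyl}-7-(TBS-oxy)chroman-4-one | [N-]=[N+]=C(C(=O)c1c(OCc2ccccc2)cc(OCc2ccccc2)cc1OCc1ccc(OCc2ccccc2)c(OCc2ccccc2)c1)c1c(O[Si](C)(C)C(C)(C)C)cc(OCc2ccccc2)c2c1O[C@H](c1ccc(OCc3ccccc3)cc1)CC2=O
A5 | alternative 2 | (2R,3R)-5,7-bis(benzyloxy)-2-[3,4-bis(benzyloxy)phenyl]-3-{(2S)-5-(benzyloxy)-2-[4-(benzyloxy)phenyl]-7-(TBS-oxy)-4-oxochroman-8-yl}chroman-4-one | O=C1C[C@@H](c2ccc(OCc3ccccc3)cc2)Oc2c1c(OCc3ccccc3)cc(O[Si](C)(C)C(C)(C)C)c2[C@H]1C(=O)c2c(OCc3ccccc3)cc(OCc3ccccc3)cc2O[C@H]1c1ccc(OCc3ccccc3)c(OCc3ccccc3)c1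
A6 | alternative 3 | (2Z)-1-[3,4-bis(benzyloxy)phenyl]-3-[2,4-bis(benzyloxy)-6-hydroxyphenyl]-2-[2,4-bis(benzyloxy)-6-(SEM-oxy)phenyl]prop-2-en-1-ol (racemic) | OC(c1ccc(OCc2ccccc2)c(OCc2ccccc2)c1)/C(c1c(OCOCC[Si](C)(C)C)cc(OCc2ccccc2)cc1OCc1ccccc1)=C\c1c(O)cc(OCc2ccccc2)cc1OCc1ccccc1
A7 | alternative 3 | (2S)-5,7-bis(benzyloxy)-2-[3,4-bis(benzyloxy)phenyl]-3-[2,4-bis(benzyloxy)-6-(SEM-oxy)phenyl]-2H-chromene | C[Si](C)(C)CCOCOc1cc(OCc2ccccc2)cc(OCc2ccccc2)c1C1=Cc2c(OCc3ccccc3)cc(OCc3ccccc3)cc2O[C@H]1c1ccc(OCc3ccccc3)c(OCc3ccccc3)c1
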